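**Plan**
1. Last cuts: the CH=CH bond of the 2,2-dimethyl-2H-pyran fused to ring B (ring-closing metathesis) and the CH=CMe2 bond of the prenyl group on ring A (cross-metathesis), both made by one ruthenium carbene in one flask.
2. Enabling feature: the pyran olefin lies between aryl carbon C3' and the O-bearing quaternary carbon on O4', so an (E)-propenyl group on C3' and a 2-methylbut-3-en-2-yl ether on O4' (ortho neighbours, gem-dimethyl) close to a six-membered ring, while the C8 allyl group of ring A can only cross-metathesise.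
3. Earlier cuts: O1–C2 of the chroman (Mitsunobu) and C3–C4 (alkylation of a ring B arylacetyl imide with a ring A benzyl bromide); C2 is the carbon of chloroform (one-carbon homologation of the ring B aldehyde).
4. Both arenes come from one aldehyde, 3-allyl-2,4-dihydroxybenzaldehyde (allylation and Claisen rearrangement of 2,4-dihydroxybenzaldehyde); ring A keeps the allyl group, ring B has it isomerised to propenyl.
5. Forward order: ring A bromide (steps 3–6), ring B imide (steps 7–12), union and chroman ring (steps 13–16), pyran ring and prenyl group (step 17), deprotection (step 18).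
6. Stereochemistry: the only stereocenter, C3 (R), is set in step 13 by the (R)-4-benzyl-2-oxazolidinone auxiliary; no later step touches it.

Key step: step 17

Remark: tert-butyl 2-methylbut-3-en-2-yl carbonate is taken as a purchased reagent; the propenyl group is drawn (E), and any (Z) isomer is carried along because this geometry is erased when propene is lost in step 17.

Abbreviations in the step lines: ArA = 3-allyl-2-[(tert-butyldimethylsilyl)oxy]-4-(methoxymethoxy)phenyl; ArB = 2-(methoxymethoxy)-4-[(2-methylbut-3-en-2-yl)oxy]-3-[(E)-prop-1-en-1-yl]phenyl.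

**Route**

Step 1
Reactants: 1 2,4-dihydroxybenzaldehyde
Product: 2 4-(allyloxy)-2-hydroxybenzaldehyde
Conditions: allyl bromide, K2CO3, acetone, 56 °C
Reagents that add atoms: allyl bromide, C=CCBr
Why: Williamson etherification should be selective for the 4-hydroxyl because the 2-hydroxyl is held in the hydrogen bond to the formyl group and is the weaker nucleophile under carbonate conditions.

Step 2
Reactants: 2 4-(allyloxy)-2-hydroxybenzaldehyde
Product: 4 3-allyl-2,4-dihydroxybenzaldehyde, via Claisen dienone 3 (not isolated)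
Conditions: PhNEt2, 195 °C
Reagents that add atoms: none
Why: Aromatic Claisen rearrangement ([3,3] shift, then enolisation of dienone 3); the chelated salicylaldehyde fixes the bonds so that the C3–C4 bond carries the double-bond character needed for migration to C3, the carbon between the two oxygens, in preference to C5.

Step 3
Reactants: 4 3-allyl-2,4-dihydroxybenzaldehyde
Product: 5 3-allyl-2-hydroxy-4-(methoxymethoxy)benzaldehyde
Conditions: MeOCH2Cl, K2CO3, acetone, 0 °C to rt
Reagents that add atoms: chloromethyl methyl ether, COCCl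
Why: The 4-hydroxyl is again the only one outside the chelate, so alkylation under weak base should stop at the mono-ether, which becomes the protected 7-hydroxyl of ring A.

Step 4
Reactants: 5 3-allyl-2-hydroxy-4-(methoxymethoxy)benzaldehyde
Product: 6 3-allyl-2-[(tert-butyldimethylsilyl)oxy]-4-(methoxymethoxy)benzaldehyde
Conditions: t-BuMe2SiCl, imidazole, DMF, rt
Reagents that add atoms: tert-butyldimethylsilyl chloride, CC(C)(C)[Si](C)(C)Cl
Why: Silylation of the remaining phenol gives a fluoride-labile mask for the future ring oxygen O1 that is orthogonal to the acetal ethers.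

Step 5
Reactants: 6 3-allyl-2-[(tert-butyldimethylsilyl)oxy]-4-(methoxymethoxy)benzaldehyde
Product: 7 {3-allyl-2-[(tert-butyldimethylsilyl)oxy]-4-(methoxymethoxy)phenyl}methanol
Conditions: NaBH4, MeOH/THF, 0 °C
Reagents that add atoms: none
Why: Borohydride reduction of an aryl aldehyde leaves the silyl ether, acetal ether and allyl group alone, and the low temperature holds back silyl migration to the new alkoxide.

Step 6
Reactants: 7 {3-allyl-2-[(tert-butyldimethylsilyl)oxy]-4-(methoxymethoxy)phenyl}methanol
Product: 8 3-allyl-2-[(tert-butyldimethylsilyl)oxy]-4-(methoxymethoxy)benzyl bromide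
Conditions: CBr4, PPh3, CH2Cl2, 0 °C; used at once
Reagents that add atoms: carbon tetrabromide, BrC(Br)(Br)Br
Why: Appel bromination is neutral and should convert the benzylic alcohol to the bromide without touching the acid-sensitive ethers.

Step 7
Reactants: 4 3-allyl-2,4-dihydroxybenzaldehyde
Product: 9 2,4-dihydroxy-3-[(E)-prop-1-en-1-yl]benzaldehyde
Conditions: RuClH(CO)(PPh3)3 (2 mol %), toluene/THF, 80 °C
Reagents that add atoms: none
Why: Ruthenium hydride-catalysed double-bond migration (hydrometalation, β-hydride elimination) moves the terminal olefin into conjugation with the arene, mainly as the (E) isomer, and gives the aryl-CH=CH handle needed on C3' for the later ring closure.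

Step 8
Reactants: 9 2,4-dihydroxy-3-[(E)-prop-1-en-1-yl]benzaldehyde
Product: 10 2-hydroxy-4-[(2-methylbut-3-en-2-yl)oxy]-3-[(E)-prop-1-en-1-yl]benzaldehyde
Conditions: tert-butyl 2-methylbut-3-en-2-yl carbonate, Pd(PPh3)4 (5 mol %), THF, 0 °C
Reagents that add atoms: tert-butyl 2-methylbut-3-en-2-yl carbonate, C=CC(C)(C)OC(=O)OC(C)(C)C
Why: Tsuji–Trost O-allylation, in which zerovalent palladium ionises the tertiary carbonate, the released tert-butoxide deprotonates the more acidic non-chelated 4-hydroxyl, and phenoxide attack at the more substituted allyl terminus under kinetic control at low temperature gives the reverse-prenyl ether.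

Step 9
Reactants: 10 2-hydroxy-4-[(2-methylbut-3-en-2-yl)oxy]-3-[(E)-prop-1-en-1-yl]benzaldehyde
Product: 11 2-(methoxymethoxy)-4-[(2-methylbut-3-en-2-yl)oxy]-3-[(E)-prop-1-en-1-yl]benzaldehyde (ArB-CHO)
Conditions: NaH, THF/DMF, 0 °C; MeOCH2Cl
Reagents that add atoms: chloromethyl methyl ether, COCCl
Why: Deprotonation with NaH breaks the chelate and the phenoxide is alkylated; the tertiary allyl ether and the aldehyde (no α-hydrogen) tolerate the base.

Step 10
Reactants: 11 ArB-CHO
Product: 12 racemic 2,2,2-trichloro-1-ArB-ethanol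
Conditions: CHCl3, DBU, 0 °C to rt
Reagents that add atoms: chloroform, ClC(Cl)Cl
Why: Base-mediated addition of trichloromethanide to the aldehyde is the first half of a Jocic–Reeve homologation; the new carbinol center is racemic and is removed in step 11.

Step 11
Reactants: 12 racemic 2,2,2-trichloro-1-ArB-ethanol
Product: 15 ArB-acetic acid, via dichloroepoxide 13 (not isolated), via acyl chloride 14 (not isolated)
Conditions: NaBH4, NaOH, t-BuOH/H2O, 55 °C; then aqueous citric acid, 0 °C
Reagents that add atoms: sodium hydroxide, [Na+].[OH-]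
Why: Jocic–Reeve-type reductive homologation, in which the alkoxide closes to dichloroepoxide 13, hydride opens it at the benzylic carbon to give acyl chloride 14, and hydroxide hydrolyses this, so the aldehyde carbon becomes the future C3 and the chloroform carbon the future C2.

Step 12
Reactants: 15 ArB-acetic acid; 16 (4R)-4-benzyl-1,3-oxazolidin-2-one
Product: 18 (4R)-4-benzyl-3-(ArB-acetyl)-1,3-oxazolidin-2-one, via mixed pivalic anhydride 17 (not isolated)
Conditions: t-BuCOCl, Et3N, THF, −20 °C; then 16, LiCl, −20 °C to rt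
Reagents that add atoms: pivaloyl chloride, CC(C)(C)C(Cl)=O (its atoms stay only in intermediate 17)
Why: N-acylation of an oxazolidinone through the mixed pivalic anhydride with LiCl/Et3N activation is standard and mild enough for the acetal and tertiary allyl ethers.

Step 13
Reactants: 18 (4R)-4-benzyl-3-(ArB-acetyl)-1,3-oxazolidin-2-one; 8 3-allyl-2-[(tert-butyldimethylsilyl)oxy]-4-(methoxymethoxy)benzyl bromide
Product: 19 (4R)-4-benzyl-3-[(2R)-3-ArA-2-ArB-propanoyl]-1,3-oxazolidin-2-one
Conditions: NaN(SiMe3)2, THF, −78 °C; then 8, −78 to −40 °C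
Reagents that add atoms: none
Why: Evans alkylation, in which the chelated (Z)-enolate is attacked by the benzylic bromide on the face opposite the C4 benzyl group of the (R)-auxiliary, sets the new center as (R), the future C3.

Step 14
Reactants: 19 (4R)-4-benzyl-3-[(2R)-3-ArA-2-ArB-propanoyl]-1,3-oxazolidin-2-one
Product: 20 (2R)-3-ArA-2-ArB-propan-1-ol
Conditions: LiBH4, MeOH (1 equiv), THF, 0 °C
Reagents that add atoms: none
Why: Reductive cleavage of the N-acyl oxazolidinone at the exocyclic carbonyl gives the primary alcohol without epimerising the α-aryl center, and the auxiliary is recovered.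

Step 15
Reactants: 20 (2R)-3-ArA-2-ArB-propan-1-ol
Product: 21 2-allyl-6-[(2R)-2-ArB-3-hydroxypropyl]-3-(methoxymethoxy)phenol
Conditions: Bu4NF, THF, 0 °C
Reagents that add atoms: none
Why: Fluoride cleaves the aryl silyl ether selectively and leaves the acetal ethers, the tertiary allyl ether and all olefins untouched.

Step 16
Reactants: 21 2-allyl-6-[(2R)-2-ArB-3-hydroxypropyl]-3-(methoxymethoxy)phenol
Product: 22 (3R)-8-allyl-3-ArB-7-(methoxymethoxy)chroman
Conditions: PPh3, DIAD, THF (0.02 M), 0 °C to rt
Reagents that add atoms: none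
Why: Intramolecular Mitsunobu etherification (6-exo-tet attack of the only free phenol on the activated primary alcohol) closes the chroman by substitution at the CH2 carbon, so the adjacent stereocenter is not involved.

Step 17
Reactants: 22 (3R)-8-allyl-3-ArB-7-(methoxymethoxy)chroman
Product: 24 (3R)-7-(methoxymethoxy)-3-[5-(methoxymethoxy)-2,2-dimethyl-2H-chromen-6-yl]-8-(3-methylbut-2-en-1-yl)chroman, via allyl chromene 23 (not isolated)
Conditions: RuCl2(H2IMes)(PCy3)(=CHPh) (second-generation Grubbs catalyst, 5 mol %), CH2Cl2 (0.005 M), 40 °C; then 2-methylbut-2-ene (excess), 25 °C, closed vessel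
Reagents that add atoms: 2-methylbut-2-ene, CC=C(C)C
Why: A ruthenium alkylidene adds across one of the two ring B olefins and the carbene so formed undergoes intramolecular [2+2] cycloaddition and cycloreversion with the other, joining the aryl-bound CH of the propenyl group to the CH next to the CMe2–O carbon with loss of propene; after 2-methylbut-2-ene is added, the same catalyst exchanges the terminal CH2 of the C8 allyl group for an isopropylidene unit, again with loss of propene. The closest known reaction types are ring-closing metathesis of 2-alkenylphenyl allyl ethers to 2H-chromenes and cross-metathesis of allylarenes with 2-methylbut-2-ene to prenylarenes. The 2,2-dimethyl-2H-pyran closes as a six-membered ring by ring-closing metathesis with the new cis double bond inside the ring, its geometry dictated by ring size. No stereocenter is formed, and C3 is remote from every reacting atom under neutral conditions. The step needs ring closure to beat intermolecular metathesis and needs the allyl group to react only in the cross-metathesis; the ortho placement of the two olefins on C3' and O4' with the gem-dimethyl group favours closure at high dilution, the tertiary vinyl group and the ortho,ortho-disubstituted propenyl group are poor intermolecular partners, and the allyl group cannot reach either of them through a ring of reasonable size. Allyl homodimers formed in the first stage re-enter cross-metathesis with the excess trisubstituted olefin, and the prenyl and chromene double bonds are inert once formed.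

Step 18
Reactants: 24 (3R)-7-(methoxymethoxy)-3-[5-(methoxymethoxy)-2,2-dimethyl-2H-chromen-6-yl]-8-(3-methylbut-2-en-1-yl)chroman
Product: 25 (3R)-3-(5-hydroxy-2,2-dimethyl-2H-chromen-6-yl)-8-(3-methylbut-2-en-1-yl)chroman-7-ol (target)
Conditions: HCl (3 M aq.), MeOH, rt to 40 °C
Reagents that add atoms: none
Why: Acid-catalysed acetal exchange with methanol removes both methoxymethyl groups as dimethoxymethane, and mild temperature with short contact should spare the prenyl and chromene olefins.

**Compound list**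

1 | 2,4-dihydroxybenzaldehyde | O=Cc1ccc(O)cc1O | starting material
2 | 4-(allyloxy)-2-hydroxybenzaldehyde | O=Cc1ccc(OCC=C)cc1O | intermediate
3 | 2-hydroxy-4-oxo-3-(prop-2-en-1-yl)cyclohexa-1,5-diene-1-carbaldehyde (racemic Claisen dienone) | O=CC1=C(O)C(CC=C)C(=O)C=C1 | intermediate
4 | 3-allyl-2,4-dihydroxybenzaldehyde | O=Cc1ccc(O)c(CC=C)c1O | intermediate
5 | 3-allyl-2-hydroxy-4-(methoxymethoxy)benzaldehyde | O=Cc1ccc(OCOC)c(CC=C)c1O | intermediate
6 | 3-allyl-2-[(tert-butyldimethylsilyl)oxy]-4-(methoxymethoxy)benzaldehyde | O=Cc1ccc(OCOC)c(CC=C)c1O[Si](C)(C)C(C)(C)C | intermediate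
7 | {3-allyl-2-[(tert-butyldimethylsilyl)oxy]-4-(methoxymethoxy)phenyl}methanol | OCc1ccc(OCOC)c(CC=C)c1O[Si](C)(C)C(C)(C)C | intermediate
8 | 3-allyl-2-[(tert-butyldimethylsilyl)oxy]-4-(methoxymethoxy)benzyl bromide | BrCc1ccc(OCOC)c(CC=C)c1O[Si](C)(C)C(C)(C)C | intermediate
9 | 2,4-dihydroxy-3-[(E)-prop-1-en-1-yl]benzaldehyde | O=Cc1ccc(O)c(/C=C/C)c1O | intermediate
10 | 2-hydroxy-4-[(2-methylbut-3-en-2-yl)oxy]-3-[(E)-prop-1-en-1-yl]benzaldehyde | O=Cc1ccc(OC(C)(C)C=C)c(/C=C/C)c1O | intermediate
11 | 2-(methoxymethoxy)-4-[(2-methylbut-3-en-2-yl)oxy]-3-[(E)-prop-1-en-1-yl]benzaldehyde | O=Cc1ccc(OC(C)(C)C=C)c(/C=C/C)c1OCOC | intermediate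
12 | 2,2,2-trichloro-1-{2-(methoxymethoxy)-4-[(2-methylbut-3-en-2-yl)oxy]-3-[(E)-prop-1-en-1-yl]phenyl}ethan-1-ol (racemic) | OC(c1ccc(OC(C)(C)C=C)c(/C=C/C)c1OCOC)C(Cl)(Cl)Cl | intermediate
13 | 2,2-dichloro-3-{2-(methoxymethoxy)-4-[(2-methylbut-3-en-2-yl)oxy]-3-[(E)-prop-1-en-1-yl]phenyl}oxirane (racemic) | ClC1(Cl)OC1c1ccc(OC(C)(C)C=C)c(/C=C/C)c1OCOC | intermediate
14 | {2-(methoxymethoxy)-4-[(2-methylbut-3-en-2-yl)oxy]-3-[(E)-prop-1-en-1-yl]phenyl}acetyl chloride | O=C(Cl)Cc1ccc(OC(C)(C)C=C)c(/C=C/C)c1OCOC | intermediate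
15 | {2-(methoxymethoxy)-4-[(2-methylbut-3-en-2-yl)oxy]-3-[(E)-prop-1-en-1-yl]phenyl}acetic acid | OC(=O)Cc1ccc(OC(C)(C)C=C)c(/C=C/C)c1OCOC | intermediate
16 | (4R)-4-benzyl-1,3-oxazolidin-2-one | O=C1N[C@H](Cc2ccccc2)CO1 | starting material
17 | {2-(methoxymethoxy)-4-[(2-methylbut-3-en-2-yl)oxy]-3-[(E)-prop-1-en-1-yl]phenyl}acetic 2,2-dimethylpropanoic anhydride | CC(C)(C)C(=O)OC(=O)Cc1ccc(OC(C)(C)C=C)c(/C=C/C)c1OCOC | intermediate
18 | (4R)-4-benzyl-3-({2-(methoxymethoxy)-4-[(2-methylbut-3-en-2-yl)oxy]-3-[(E)-prop-1-en-1-yl]phenyl}acetyl)-1,3-oxazolidin-2-one | O=C(Cc1ccc(OC(C)(C)C=C)c(/C=C/C)c1OCOC)N1[C@H](Cc2ccccc2)COC1=O | intermediate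
19 | (4R)-4-benzyl-3-[(2R)-3-{3-allyl-2-[(tert-butyldimethylsilyl)oxy]-4-(methoxymethoxy)phenyl}-2-{2-(methoxymethoxy)-4-[(2-methylbut-3-en-2-yl)oxy]-3-[(E)-prop-1-en-1-yl]phenyl}propanoyl]-1,3-oxazolidin-2-one | O=C([C@H](Cc1ccc(OCOC)c(CC=C)c1O[Si](C)(C)C(C)(C)C)c1ccc(OC(C)(C)C=C)c(/C=C/C)c1OCOC)N1[C@H](Cc2ccccc2)COC1=O | intermediate
20 | (2R)-3-{3-allyl-2-[(tert-butyldimethylsilyl)oxy]-4-(methoxymethoxy)phenyl}-2-{2-(methoxymethoxy)-4-[(2-methylbut-3-en-2-yl)oxy]-3-[(E)-prop-1-en-1-yl]phenyl}propan-1-ol | OC[C@H](Cc1ccc(OCOC)c(CC=C)c1O[Si](C)(C)C(C)(C)C)c1ccc(OC(C)(C)C=C)c(/C=C/C)c1OCOC | intermediate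
21 | 2-allyl-6-[(2R)-3-hydroxy-2-{2-(methoxymethoxy)-4-[(2-methylbut-3-en-2-yl)oxy]-3-[(E)-prop-1-en-1-yl]phenyl}propyl]-3-(methoxymethoxy)phenol | OC[C@H](Cc1ccc(OCOC)c(CC=C)c1O)c1ccc(OC(C)(C)C=C)c(/C=C/C)c1OCOC | intermediate
22 | (3R)-8-allyl-7-(methoxymethoxy)-3-{2-(methoxymethoxy)-4-[(2-methylbut-3-en-2-yl)oxy]-3-[(E)-prop-1-en-1-yl]phenyl}chroman | C=CCc1c(OCOC)ccc2c1OC[C@@H](c1ccc(OC(C)(C)C=C)c(/C=C/C)c1OCOC)C2 | intermediate
23 | (3R)-8-allyl-7-(methoxymethoxy)-3-[5-(methoxymethoxy)-2,2-dimethyl-2H-chromen-6-yl]chroman | C=CCc1c(OCOC)ccc2c1OC[C@@H](c1ccc3c(c1OCOC)C=CC(C)(C)O3)C2 | intermediate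
24 | (3R)-7-(methoxymethoxy)-3-[5-(methoxymethoxy)-2,2-dimethyl-2H-chromen-6-yl]-8-(3-methylbut-2-en-1-yl)chroman | CC(C)=CCc1c(OCOC)ccc2c1OC[C@@H](c1ccc3c(c1OCOC)C=CC(C)(C)O3)C2 | intermediate
25 | (3R)-3-(5-hydroxy-2,2-dimethyl-2H-chromen-6-yl)-8-(3-methylbut-2-en-1-yl)chroman-7-ol | CC(C)=CCc1c(O)ccc2c1OC[C@@H](c1ccc3c(c1O)C=CC(C)(C)O3)C2 | target

**Step count**

Total: 18 steps. Longest linear sequence: 14 steps (1, 2, 7–18) from 2,4-dihydroxybenzaldehyde.

**Steps most likely to fail**

Step 17. The catalyst may be used up in intermolecular metathesis at the unhindered allyl group of ring A (dimers, oligomers) before it engages the two hindered olefins on ring B, and heating to force the closure would start Claisen rearrangement of the tertiary allyl aryl ether. The fallback sets out from 18 and comes back at 23: the ring is closed before the fragments are joined, where no third olefin is present and a small, robust substrate allows a higher catalyst loading. Imide 18 with RuCl2(H2IMes)(PCy3)(=CHPh) in CH2Cl2 at 40 °C should give the chromene imide F1. Its enolate (NaN(SiMe3)2, THF, −78 °C) with bromide 8 should give the benzylated chromene imide F2 under the same auxiliary control as in step 13. LiBH4/MeOH should then give the chromene alcohol F3, Bu4NF the chromene phenol F4, and Mitsunobu closure (PPh3, DIAD) the allyl chromene 23, which needs only the cross-metathesis with 2-methylbut-2-ene of step 17 to reach 24.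

Step 11. Hydroxide or tert-butoxide may outrun hydride in opening the electron-rich benzylic dichloroepoxide (giving an α-oxygenated acid), or the carbinol may revert to the aldehyde under base. The fallback sets out from 11 and comes back at 15. Wittig methoxymethylenation (Ph3P(CH2OMe)Cl, KOtBu, THF, 0 °C) should give the enol ether F5 as an E/Z mixture. Brief hydrolysis with pyridinium p-toluenesulfonate in wet acetone should give the arylacetaldehyde F6, and Pinnick oxidation (NaClO2, NaH2PO4, 2-methylbut-2-ene, t-BuOH/H2O) should give acid 15.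

Step 18. Under acid the freed C7 hydroxyl may add across the prenyl double bond (closure of a dimethyldihydropyran onto ring A), or the chromene olefin may be hydrated before both acetal ethers are gone. The fallback sets out from 23 and comes back at 25: step 17 is stopped after the ring closure and 23 is isolated. The methoxymethyl groups are removed (HCl, MeOH, 40 °C) while the side chain is still an allyl group, which should not cyclise under these conditions, to give the allyl diphenol F7. Cross-metathesis of F7 with 2-methylbut-2-ene (same ruthenium catalyst, CH2Cl2, 25 °C) should then give 25 directly, so that the ortho-prenyl phenol never meets acid.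

**Further compounds**

F1 | step 17 | (4R)-4-benzyl-3-{[5-(methoxymethoxy)-2,2-dimethyl-2H-chromen-6-yl]acetyl}-1,3-oxazolidin-2-one | O=C(Cc1ccc2OC(C)(C)C=Cc2c1OCOC)N1[C@H](Cc2ccccc2)COC1=O
F2 | step 17 | (4R)-4-benzyl-3-[(2R)-3-{3-allyl-2-[(tert-butyldimethylsilyl)oxy]-4-(methoxymethoxy)phenyl}-2-[5-(methoxymethoxy)-2,2-dimethyl-2H-chromen-6-yl]propanoyl]-1,3-oxazolidin-2-one | O=C([C@H](Cc1ccc(OCOC)c(CC=C)c1O[Si](C)(C)C(C)(C)C)c1ccc2OC(C)(C)C=Cc2c1OCOC)N1[C@H](Cc2ccccc2)COC1=O
F3 | step 17 | (2R)-3-{3-allyl-2-[(tert-butyldimethylsilyl)oxy]-4-(methoxymethoxy)phenyl}-2-[5-(methoxymethoxy)-2,2-dimethyl-2H-chromen-6-yl]propan-1-ol | OC[C@H](Cc1ccc(OCOC)c(CC=C)c1O[Si](C)(C)C(C)(C)C)c1ccc2OC(C)(C)C=Cc2c1OCOC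
F4 | step 17 | 2-allyl-6-{(2R)-3-hydroxy-2-[5-(methoxymethoxy)-2,2-dimethyl-2H-chromen-6-yl]propyl}-3-(methoxymethoxy)phenol | OC[C@H](Cc1ccc(OCOC)c(CC=C)c1O)c1ccc2OC(C)(C)C=Cc2c1OCOC
F5 | step 11 | 1-(2-methoxyethenyl)-2-(methoxymethoxy)-4-[(2-methylbut-3-en-2-yl)oxy]-3-[(E)-prop-1-en-1-yl]benzene (E/Z mixture at the enol ether) | COC=Cc1ccc(OC(C)(C)C=C)c(/C=C/C)c1OCOC
F6 | step 11 | {2-(methoxymethoxy)-4-[(2-methylbut-3-en-2-yl)oxy]-3-[(E)-prop-1-en-1-yl]phenyl}acetaldehyde | O=CCc1ccc(OC(C)(C)C=C)c(/C=C/C)c1OCOC
F7 | step 18 | (3R)-8-allyl-3-(5-hydroxy-2,2-dimethyl-2H-chromen-6-yl)chroman-7-ol | C=CCc1c(O)ccc2c1OC[C@@H](c1ccc3c(c1O)C=CC(C)(C)O3)C2
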